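The easy mistake with curves that start with a lag is to compare two runs at one clock time, since the run that is ahead is then also at a later stage. I compared them at one share of the charge instead.

| flask | starting material | coupling partner | time |
|---|---|---|---|
| ash | 100 mM | 200 mM |  |
| birch | 60.0 mM | 160 mM |  |
| alder | 100 mM | 300 mM |  |
| elm | 100 mM | 200 mM | 24 h |

- ash run (time / h: [target] / mM): 0.43: 0.5; 1.3: 3.3; 2.5: 8.9; 4.0: 13.0; 5.7: 22.8; 7.6: 28.9; 9.7: 33.4; 12: 37.9
- birch run (time / h: [target] / mM): 0.43: 0; 1.3: 3.5; 2.5: 3.9; 4.0: 6.7; 5.7: 8.3; 7.6: 11.8; 9.7: 12.6; 12: 14.6
- alder run (time / h: [target] / mM): 0.43: 0; 1.3: 2.9; 2.5: 12.2; 4.0: 19.6; 5.7: 30.4; 7.6: 35.4; 9.7: 35.8; 12: 32.0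

(scatter of a reading: 1 mM)

- reaction order in [coupling partner] at the outset, round the charge of the ash run, defined at two percent of the starting material turned into target
- reaction order in [starting material] at the outset, round the charge of the ash run, defined at two percent of the starting material turned into target (one fixed amount of target, the same in the runs compared)
- target in the elm run at 24 h, as a share of the starting material charged

- Overall: starting material + coupling partner -> target.
- Constant volume, constant temperature.
- An order is taken over about fifteen percent of the charge, up and down.

Ash and alder have the same charge of starting material and differ in partner. Alder read 30.4% of its charge at 5.7 h, and ash read nearly that, 28.9%, at 7.6 h. The clock ratio, the hours the slower run takes to reach a share of the charge for each hour the faster run takes, is here a reading of 1.33. Over the partner step of 1.50, I took it as an order of 0.710 in partner. Birch read 8.30% of ash's charge at 5.7 h, where ash read 8.90% at 2.5 h, and after the partner's part that left me 1.30 in starting material.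

The two runs end apart. Alder's readings fell from 35.8% at 9.7 h to 32.0% at 12 h, while ash still rose. Taking alder's highest reading as its top, I put ash's top by the clock ratio near 12.9 h, later than ash's last reading. For ash I took alder's fall, slowed by the same ratio, as 0.0366 h⁻¹. Elm repeats ash's charge, so with ash's last reading as the top I expected 25.3% at 24 h.

The forecast said 0.75 in partner, 1.3 in starting material and 33% of the charge in elm, holding that “a build-up phase dilutes apparent orders at fixed product”. Its share for elm is higher than mine.

The flask gave 0.71 in partner, 0.83 in starting material and 31.1% of the charge in elm.

    starting material + coupling partner ⇌ intermediate (0.5652 L mol⁻¹ h⁻¹, 0.6444 h⁻¹)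
    intermediate → target (0.3672 h⁻¹)
    target + coupling partner → side product (0.7848 L mol⁻¹ h⁻¹)
    starting material + coupling partner + target → 2 target (20.41 L² mol⁻² h⁻¹)

At the early amount asked, alder's rate over ash's was 1.3, beside the clock ratio of 1.33. In elm, starting material and partner formed the intermediate, which gave the first target, and as target gathered, the step taking starting material, partner and target (autocatalysis) added more. Meanwhile partner turned target into side product, and target stood at 31.1% of the charge at 24 h.

The data are calculated with made-up constants; scatter was added.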